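**Retrosynthetic overview**
- Target 16 ⇒ trisilyl chalcone 15 ⇒ dihydrobenzofuran 10 + cinnamoyl N-methoxy-N-methylamide 13: the C7–C(=O) bond comes from lithiation of C7, which lies between O1 and the 6-OMe group, followed by acyl substitution.
- 10 ⇒ tosylhydrazone 8: ring B (O1–C2–C3–C3a–C7a) is opened at C2–C3. The strategy rests on C2 being an ether carbon (O1–C2H–CMe2OH) that sits 1,5 to the benzylic C3 across O1, C7a and C3a, so C3 can be an aryl carbene carbon and C2 the O–CH2 of a 2-hydroxy-2-methylpropyl aryl ether.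
- 8 ⇒ 2,4,6-trihydroxybenzaldehyde 1: para O-methylation, phenoxide opening of 2,2-dimethyloxirane 3, two silylations, condensation with 7.
- Ring order: benzene ring A comes from 1; ring B is the only ring formed, in the key step; the 4-hydroxyphenyl ring C arrives with 13 (from 11 and 12).

Key step: step 6

Assumption: [Co(Por*)] is the divalent cobalt complex of D2-symmetric 5,15-bis(3,5-di-tert-butylphenyl)-10,20-bis[2,6-bis(2,2-dimethylcyclopropanecarboxamido)phenyl]porphyrin; its sense of induction on this ether substrate is to be fixed by a trial run, and the ligand antipode that gives (S)-10 is then used (both antipodes are equally accessible).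

Step 1
Reactants: 1 2,4,6-trihydroxybenzaldehyde
Product: 2 2,6-dihydroxy-4-methoxybenzaldehyde
Conditions: Me2SO4 (1.0 equiv), K2CO3 (1.0 equiv), acetone, 0 °C → rt
Reagents that add atoms: dimethyl sulfate, COS(=O)(=O)OC
Why: Williamson-type O-methylation; the 4-OH is para to the formyl group and not hydrogen-bonded to it, so it is the most acidic and most nucleophilic hydroxyl and should react before the two chelated ortho hydroxyls.

Step 2
Reactants: 2 2,6-dihydroxy-4-methoxybenzaldehyde; 3 2,2-dimethyloxirane
Product: 4 2-hydroxy-6-(2-hydroxy-2-methylpropoxy)-4-methoxybenzaldehyde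
Conditions: 3 (1.5 equiv), K2CO3 (0.3 equiv), DMF, 90 °C, sealed tube
Reagents that add atoms: none
Why: Base-catalysed SN2 opening of the epoxide by the phenoxide at the unsubstituted CH2 carbon; the two ortho hydroxyls of 2 are equivalent, and the one left over stays chelated to the aldehyde and deactivated, which should hold the reaction at mono-alkylation.

Step 3
Reactants: 4 2-hydroxy-6-(2-hydroxy-2-methylpropoxy)-4-methoxybenzaldehyde
Product: 5 2-(2-hydroxy-2-methylpropoxy)-4-methoxy-6-(triisopropylsilyloxy)benzaldehyde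
Conditions: TIPSCl (1.2 equiv), imidazole (2.5 equiv), DMF, rt
Reagents that add atoms: triisopropylsilyl chloride, CC(C)[Si](Cl)(C(C)C)C(C)C
Why: Silyl ether formation at the phenol only, since the tertiary alcohol is too hindered for this silyl chloride; the bulky group later shields C5 and offers no C–H within reach of the carbene carbon.

Step 4
Reactants: 5 2-(2-hydroxy-2-methylpropoxy)-4-methoxy-6-(triisopropylsilyloxy)benzaldehyde
Product: 6 4-methoxy-2-[2-methyl-2-(triethylsilyloxy)propoxy]-6-(triisopropylsilyloxy)benzaldehyde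
Conditions: TESOTf (1.3 equiv), 2,6-lutidine (2 equiv), CH2Cl2, −78 → 0 °C
Reagents that add atoms: triethylsilyl trifluoromethanesulfonate, CC[Si](CC)(CC)OS(=O)(=O)C(F)(F)F
Why: Silylation of the hindered tertiary alcohol with a silyl triflate and a non-nucleophilic base; the aldehyde has no α-hydrogen and the aryl silyl ether is inert under these conditions.

Step 5
Reactants: 6 4-methoxy-2-[2-methyl-2-(triethylsilyloxy)propoxy]-6-(triisopropylsilyloxy)benzaldehyde; 7 p-toluenesulfonyl hydrazide
Product: 8 (E)-N'-{4-methoxy-2-[2-methyl-2-(triethylsilyloxy)propoxy]-6-(triisopropylsilyloxy)benzylidene}-4-methylbenzenesulfonohydrazide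
Conditions: 7 (1.05 equiv), MeOH/THF, rt
Reagents that add atoms: none
Why: Hydrazone condensation of the aldehyde with the sulfonyl hydrazide gives the bench-stable (E)-N-tosylhydrazone, and the neutral medium should leave both silyl ethers in place.

Step 6
Reactants: 8 (E)-N'-{4-methoxy-2-[2-methyl-2-(triethylsilyloxy)propoxy]-6-(triisopropylsilyloxy)benzylidene}-4-methylbenzenesulfonohydrazide
Product: 10 (2S)-6-methoxy-2-[2-(triethylsilyloxy)propan-2-yl]-4-(triisopropylsilyloxy)-2,3-dihydro-1-benzofuran, via aryldiazomethane 9 (not isolated)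
Conditions: Cs2CO3 (2 equiv), [Co(Por*)] (2–5 mol %), 1,4-dioxane, 40–60 °C, N2
Reagents that add atoms: none
Why: Cs2CO3 deprotonates the hydrazone and loss of sulfinate (Bamford–Stevens) releases aryldiazomethane 9, which the divalent cobalt porphyrin converts, with loss of N2, into a trivalent cobalt carbene radical carrying its spin on the future C3; this radical takes a hydrogen atom from the O–CH2 group through a six-membered transition state (1,5-hydrogen atom transfer), and the α-alkoxy radical formed at C2 attacks C3 with homolysis of the Co–C bond, which makes the C2–C3 bond and returns the catalyst. The closest known reaction type is the cobalt porphyrin metalloradical C–H alkylation of aryldiazomethanes generated in situ from tosylhydrazones, which gives 2-substituted indolines and related five-membered rings by the same abstraction and radical substitution sequence. Ring B (O1–C2–C3–C3a–C7a) closes as a 5-exo-tet radical substitution at the cobalt-bound carbon. The C2 stereocentre is set in this bond-forming event by the chiral pocket built from the four cyclopropanecarboxamide arms of the porphyrin, which exposes one face of the planar C2 radical to C3; C2 is then a plain ether carbon and cannot epimerise. The step needs site selectivity and enantioselectivity: the ether methylene is the only C–H that reaches the carbene carbon through a six-membered transition state, because the other ortho oxygen carries a silyl group whose nearest C–H bonds lie one atom further away and are unactivated, and the slow release of 9 from the hydrazone salt should keep azine and stilbene formation from competing.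

Step 7
Reactants: 11 4-(tert-butyldimethylsilyloxy)benzaldehyde; 12 diethyl {2-[methoxy(methyl)amino]-2-oxoethyl}phosphonate
Product: 13 (E)-3-[4-(tert-butyldimethylsilyloxy)phenyl]-N-methoxy-N-methylprop-2-enamide
Conditions: NaH (1.1 equiv), THF, 0 °C → rt
Reagents that add atoms: none
Why: Horner–Wadsworth–Emmons olefination with a stabilised phosphonate anion should give the trans (E) cinnamoyl amide, and the aryl silyl ether tolerates the non-nucleophilic anion.

Step 8
Reactants: 10 (2S)-6-methoxy-2-[2-(triethylsilyloxy)propan-2-yl]-4-(triisopropylsilyloxy)-2,3-dihydro-1-benzofuran; 13 (E)-3-[4-(tert-butyldimethylsilyloxy)phenyl]-N-methoxy-N-methylprop-2-enamide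
Product: 15 (E)-3-[4-(tert-butyldimethylsilyloxy)phenyl]-1-{(2S)-6-methoxy-2-[2-(triethylsilyloxy)propan-2-yl]-4-(triisopropylsilyloxy)-2,3-dihydro-1-benzofuran-7-yl}prop-2-en-1-one, via C7 aryllithium 14 (not isolated)
Conditions: n-BuLi (1.05 equiv), THF, 0 °C; then 13 (1.2 equiv), −78 → 0 °C; aq. NH4Cl
Reagents that add atoms: none
Why: Directed ortho-metalation followed by Weinreb ketone synthesis; C7–H lies between the ring oxygen O1 and the 6-methoxy group and is the best coordinated and most acidic site, whereas C5 is shielded by the non-coordinating triisopropylsilyloxy group, and the aryllithium adds 1,2 to the amide to give a chelated tetrahedral adduct that releases the enone only on work-up, so over-addition is avoided and C2 is untouched.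

Step 9
Reactants: 15 (E)-3-[4-(tert-butyldimethylsilyloxy)phenyl]-1-{(2S)-6-methoxy-2-[2-(triethylsilyloxy)propan-2-yl]-4-(triisopropylsilyloxy)-2,3-dihydro-1-benzofuran-7-yl}prop-2-en-1-one
Product: 16 (E)-1-[(2S)-4-hydroxy-2-(2-hydroxypropan-2-yl)-6-methoxy-2,3-dihydro-1-benzofuran-7-yl]-3-(4-hydroxyphenyl)prop-2-en-1-one
Conditions: Bu4NF (4 equiv), AcOH (4 equiv), THF, 0 °C → rt
Reagents that add atoms: none
Why: Fluoride-mediated desilylation removes the two aryl silyl ethers and the tertiary triethylsilyl ether; acetic acid buffers the phenoxides, the ketone has no free ortho hydroxyl so no flavanone can form, and the C2 ether stereocentre and the (E)-enone should be unaffected.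

**Compound list**
1 | 2,4,6-trihydroxybenzaldehyde | O=Cc1c(O)cc(O)cc1O | starting material
2 | 2,6-dihydroxy-4-methoxybenzaldehyde | COc1cc(O)c(C=O)c(O)c1 | intermediate
3 | 2,2-dimethyloxirane | CC1(C)CO1 | starting material
4 | 2-hydroxy-6-(2-hydroxy-2-methylpropoxy)-4-methoxybenzaldehyde | COc1cc(O)c(C=O)c(OCC(C)(C)O)c1 | intermediate
5 | 2-(2-hydroxy-2-methylpropoxy)-4-methoxy-6-(triisopropylsilyloxy)benzaldehyde | COc1cc(OCC(C)(C)O)c(C=O)c(O[Si](C(C)C)(C(C)C)C(C)C)c1 | intermediate
6 | 4-methoxy-2-[2-methyl-2-(triethylsilyloxy)propoxy]-6-(triisopropylsilyloxy)benzaldehyde | COc1cc(OCC(C)(C)O[Si](CC)(CC)CC)c(C=O)c(O[Si](C(C)C)(C(C)C)C(C)C)c1 | intermediate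
7 | p-toluenesulfonyl hydrazide | Cc1ccc(cc1)S(=O)(=O)NN | starting material
8 | (E)-N'-{4-methoxy-2-[2-methyl-2-(triethylsilyloxy)propoxy]-6-(triisopropylsilyloxy)benzylidene}-4-methylbenzenesulfonohydrazide | COc1cc(OCC(C)(C)O[Si](CC)(CC)CC)c(/C=N/NS(=O)(=O)c2ccc(C)cc2)c(O[Si](C(C)C)(C(C)C)C(C)C)c1 | intermediate
9 | 2-(diazomethyl)-5-methoxy-1-[2-methyl-2-(triethylsilyloxy)propoxy]-3-(triisopropylsilyloxy)benzene | COc1cc(OCC(C)(C)O[Si](CC)(CC)CC)c(C=[N+]=[N-])c(O[Si](C(C)C)(C(C)C)C(C)C)c1 | intermediate
10 | (2S)-6-methoxy-2-[2-(triethylsilyloxy)propan-2-yl]-4-(triisopropylsilyloxy)-2,3-dihydro-1-benzofuran | COc1cc(O[Si](C(C)C)(C(C)C)C(C)C)c2c(c1)O[C@H](C(C)(C)O[Si](CC)(CC)CC)C2 | intermediate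
11 | 4-(tert-butyldimethylsilyloxy)benzaldehyde | O=Cc1ccc(O[Si](C)(C)C(C)(C)C)cc1 | starting material
12 | diethyl {2-[methoxy(methyl)amino]-2-oxoethyl}phosphonate | CCOP(=O)(CC(=O)N(C)OC)OCC | starting material
13 | (E)-3-[4-(tert-butyldimethylsilyloxy)phenyl]-N-methoxy-N-methylprop-2-enamide | CON(C)C(=O)/C=C/c1ccc(O[Si](C)(C)C(C)(C)C)cc1 | intermediate
14 | [(2S)-6-methoxy-2-[2-(triethylsilyloxy)propan-2-yl]-4-(triisopropylsilyloxy)-2,3-dihydro-1-benzofuran-7-yl]lithium | COc1cc(O[Si](C(C)C)(C(C)C)C(C)C)c2c(c1[Li])O[C@H](C(C)(C)O[Si](CC)(CC)CC)C2 | intermediate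
15 | (E)-3-[4-(tert-butyldimethylsilyloxy)phenyl]-1-{(2S)-6-methoxy-2-[2-(triethylsilyloxy)propan-2-yl]-4-(triisopropylsilyloxy)-2,3-dihydro-1-benzofuran-7-yl}prop-2-en-1-one | COc1cc(O[Si](C(C)C)(C(C)C)C(C)C)c2c(c1C(=O)/C=C/c1ccc(O[Si](C)(C)C(C)(C)C)cc1)O[C@H](C(C)(C)O[Si](CC)(CC)CC)C2 | intermediate
16 | (E)-1-[(2S)-4-hydroxy-2-(2-hydroxypropan-2-yl)-6-methoxy-2,3-dihydro-1-benzofuran-7-yl]-3-(4-hydroxyphenyl)prop-2-en-1-one | COc1cc(O)c2c(c1C(=O)/C=C/c1ccc(O)cc1)O[C@H](C(C)(C)O)C2 | target

**Step count**
Total steps: 9. Longest linear sequence: 8 (steps 1–6, 8, 9, from 1); step 7 is the side branch.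

**Steps most likely to fail**

Step 6. The hydrogen abstraction or the radical ring closure at the neopentyl-type methylene may be slower than dimerisation of the diazo compound, or the crowded tertiary silyl ether may erode facial discrimination in the catalyst pocket. The fallback replaces the C–H alkylation by asymmetric hydrogenation of a preformed benzofuran; it sets out from 2 and comes back at 10. Rap–Stoermer condensation of 2 with chloroacetone (K2CO3, DMF, 80 °C) should give 1-(4-hydroxy-6-methoxy-1-benzofuran-2-yl)ethan-1-one F1. Silylation of the phenol (TIPSCl, imidazole, DMF) would give 1-[6-methoxy-4-(triisopropylsilyloxy)-1-benzofuran-2-yl]ethan-1-one F2. Addition of MeMgBr (THF, 0 °C) would give 2-[6-methoxy-4-(triisopropylsilyloxy)-1-benzofuran-2-yl]propan-2-ol F3, and TESOTf/2,6-lutidine would give 6-methoxy-2-[2-(triethylsilyloxy)propan-2-yl]-4-(triisopropylsilyloxy)-1-benzofuran F4. Hydrogenation of the furan C2=C3 bond of F4 under H2 in hexane, with the chiral catalyst formed from [Ru(cod)(2-methylallyl)2], 1,3-bis[(R)-1-(naphthalen-1-yl)ethyl]-4,5-dihydroimidazolium tetrafluoroborate and KOt-Bu (ligand antipode chosen for the (S)-product), would then deliver 10.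

Step 8. The hindered 2,6-dioxygenated aryllithium may add to the β-carbon of the cinnamoyl unit or act as a base and cleave the N–OMe group instead of attacking the amide carbonyl. The fallback replaces acyl substitution by aldehyde addition and oxidation; it sets out from 13 and from 14 (generated from 10 as in step 8) and comes back at 15. Reduction of 13 with i-Bu2AlH (THF, −78 °C) should give (E)-3-[4-(tert-butyldimethylsilyloxy)phenyl]prop-2-enal F5. Addition of 14 to this more reactive, 1,2-selective electrophile at −78 °C would give (E)-3-[4-(tert-butyldimethylsilyloxy)phenyl]-1-{(2S)-6-methoxy-2-[2-(triethylsilyloxy)propan-2-yl]-4-(triisopropylsilyloxy)-2,3-dihydro-1-benzofuran-7-yl}prop-2-en-1-ol F6 as a mixture of carbinol epimers. This acid-sensitive alcohol would be oxidised at once with MnO2 (CH2Cl2, rt) to 15.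

Step 1. Over-methylation at the chelated ortho hydroxyls or C-methylation of the phloroglucinol ring may compete with the single para O-methylation. The fallback replaces selective alkylation by exhaustive methylation and chelation-controlled demethylation; it sets out from 1 and comes back at 2. Excess Me2SO4 with K2CO3 in refluxing acetone should give 2,4,6-trimethoxybenzaldehyde F7 (also commercially available). Excess AlCl3 in refluxing CH2Cl2, bound to the formyl oxygen, would then cleave only the two ortho methyl ethers and give 2.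

**Further compounds**
F1 | step 6 | 1-(4-hydroxy-6-methoxy-1-benzofuran-2-yl)ethan-1-one | COc1cc(O)c2cc(C(C)=O)oc2c1
F2 | step 6 | 1-[6-methoxy-4-(triisopropylsilyloxy)-1-benzofuran-2-yl]ethan-1-one | COc1cc(O[Si](C(C)C)(C(C)C)C(C)C)c2cc(C(C)=O)oc2c1
F3 | step 6 | 2-[6-methoxy-4-(triisopropylsilyloxy)-1-benzofuran-2-yl]propan-2-ol | COc1cc(O[Si](C(C)C)(C(C)C)C(C)C)c2cc(C(C)(C)O)oc2c1
F4 | step 6 | 6-methoxy-2-[2-(triethylsilyloxy)propan-2-yl]-4-(triisopropylsilyloxy)-1-benzofuran | COc1cc(O[Si](C(C)C)(C(C)C)C(C)C)c2cc(C(C)(C)O[Si](CC)(CC)CC)oc2c1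
F5 | step 8 | (E)-3-[4-(tert-butyldimethylsilyloxy)phenyl]prop-2-enal | O=C/C=C/c1ccc(O[Si](C)(C)C(C)(C)C)cc1
F6 | step 8 | (E)-3-[4-(tert-butyldimethylsilyloxy)phenyl]-1-{(2S)-6-methoxy-2-[2-(triethylsilyloxy)propan-2-yl]-4-(triisopropylsilyloxy)-2,3-dihydro-1-benzofuran-7-yl}prop-2-en-1-ol | COc1cc(O[Si](C(C)C)(C(C)C)C(C)C)c2c(c1C(O)/C=C/c1ccc(O[Si](C)(C)C(C)(C)C)cc1)O[C@H](C(C)(C)O[Si](CC)(CC)CC)C2
F7 | step 1 | 2,4,6-trimethoxybenzaldehyde | COc1cc(OC)c(C=O)c(OC)c1
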